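Assumption: hydroazulene intermediates are numbered as azulenes (carbonyl or carbinol carbon = C5) and benzoxepanes as 1‑benzoxepines; the oxepane carbinol centre (3S) carried from step 15 to step 22 is temporary and is erased in step 23.

**Retrosynthetic overview**

1. Target 39 ← oxidation of the oxepane carbinol of triol 38 ← desilylation of 37. Compound 37 is cut at the bond between the hydroazulene stereocentre and the ethylene bridge: a copper‑catalysed, phosphine‑directed syn‑SN2′ coupling of allylic ester 19 (left fragment) with the B‑alkyl‑9‑BBN borate made from vinyl benzoxepane 34 (right fragment).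
2. Right fragment 34 ← equatorial methyl addition to ketone 32 ← oxepane and cyclohexanone formed in one epoxonium oxa/carbacyclisation of acyclic bis‑epoxide dienol ether 30 ← Shi epoxidation ← Negishi carboalumination and Negishi coupling (23 + 24).
3. Left fragment 19 ← CBS reduction and esterification of enone 16 ← SmI2 ketyl–olefin closure of the cyclopentane on cycloheptadienone 15 ← Saegusa–Ito ring expansion of the asymmetric conjugate adduct of cyclohexadienone 5 ← Robinson annulation (1 + 2).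
4. Ring order: right – oxepane then cyclohexane (same step); left – six‑membered ring, expanded to seven, then the five‑membered ring; the two bicycles are joined last.

**Left fragment**

Step 1
Reactants: 1 isobutyraldehyde; 2 pent‑1‑en‑3‑one
Product: 4 2,4,4‑trimethylcyclohex‑2‑en‑1‑one, via keto aldehyde 3 (not isolated)
Conditions: H2SO4 (cat.), PhH, 45 °C, then reflux (Dean–Stark)
Reagents that add atoms: none
Why: Robinson annulation, in which Michael addition of the aldehyde enol gives 3 and the ethyl‑ketone CH2 then closes onto the non‑enolisable aldehyde by aldol condensation; no stereocentre is formed.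

Step 2
Reactants: 4 2,4,4‑trimethylcyclohex‑2‑en‑1‑one
Product: 5 2,4,4‑trimethylcyclohexa‑2,5‑dien‑1‑one
Conditions: DDQ (1.3 equiv), TsOH (cat.), 1,4‑dioxane, 100 °C
Reagents that add atoms: none
Why: DDQ dehydrogenation through the cross‑conjugated dienol stops at the dienone because the quaternary C4 prevents aromatisation.

Step 3
Reactants: 6 but‑3‑en‑2‑one
Product: 8 2‑(2‑bromoethyl)‑2‑methyl‑1,3‑dioxolane, via 4‑bromobutan‑2‑one 7 (not isolated)
Conditions: HBr (g), CH2Cl2, 0 °C; then HOCH2CH2OH, TsOH (cat.), 25 °C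
Reagents that add atoms: hydrogen bromide, Br; ethane‑1,2‑diol, OCCO
Why: Conjugate hydrobromination followed by acid‑catalysed ketalisation (ketone protection) gives a Grignard‑compatible 3‑oxobutyl synthon.

Step 4
Reactants: 8 2‑(2‑bromoethyl)‑2‑methyl‑1,3‑dioxolane; 5 2,4,4‑trimethylcyclohexa‑2,5‑dien‑1‑one
Product: 11 (3S)‑silyl dienol ether, via Grignard reagent 9 (not isolated), via magnesium dienolate 10 (not isolated)
Conditions: Mg, THF, 25 °C; then 5, CuBr·SMe2 (5 mol%), 1‑[2‑(diphenylphosphino)ferrocenyl]ethyldicyclohexylphosphine (6 mol%, the Josiphos antipode that furnishes the 3S product), t‑BuOMe, −78 °C; then Me3SiCl, Et3N, DMPU, −78 → 0 °C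
Reagents that add atoms: chlorotrimethylsilane, C[Si](C)(C)Cl
Why: Copper‑catalysed asymmetric conjugate addition of the Grignard reagent to the unsubstituted enone arm (the α‑methyl arm is less electrophilic), with the chiral diphosphine selecting the alkene face to give the S centre (the sense is checked in a test run), and the enolate is trapped regiospecifically as the cross‑conjugated silyl dienol ether.

Step 5
Reactants: 11 (3S)‑silyl dienol ether
Product: 12 (1R,5S,6S)‑siloxycyclopropane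
Conditions: Et2Zn, CH2I2, CH2Cl2, 0 °C
Reagents that add atoms: diiodomethane, ICI
Why: Furukawa–Simmons–Smith cyclopropanation is selective for the electron‑rich silyl enol ether alkene and occurs anti to the neighbouring side chain (these two new centres are lost in step 6).

Step 6
Reactants: 12 (1R,5S,6S)‑siloxycyclopropane
Product: 15 (5S)‑2,4,4‑trimethyl‑5‑(3‑oxobutyl)cyclohepta‑2,6‑dien‑1‑one, via chloro ketone 13 (not isolated), via dienone ketal 14 (not isolated)
Conditions: FeCl3 (2.2 equiv), DMF, 0 °C; NaOAc, MeOH, 65 °C; then 1 M HCl, THF, 25 °C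
Reagents that add atoms: water, O
Why: Saegusa–Ito ring expansion (one‑electron oxidation of the siloxycyclopropane, scission of the internal bond, chlorine transfer, then loss of HCl) gives the cross‑conjugated cycloheptadienone, and aqueous acid frees the methyl ketone without touching the S centre.

Step 7
Reactants: 15 (5S)‑2,4,4‑trimethyl‑5‑(3‑oxobutyl)cyclohepta‑2,6‑dien‑1‑one
Product: 16 (3S,3aS,8aS)‑3‑hydroxy‑3,6,8,8‑tetramethyl‑2,3,3a,4,8,8a‑hexahydroazulen‑5(1H)‑one
Conditions: SmI2 (2.2 equiv), t‑BuOH (2 equiv), THF/HMPA, −78 °C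
Reagents that add atoms: none
Why: Samarium diiodide ketyl–olefin (ketone–enone) 5‑exo reductive cyclisation onto the β‑carbon next to the tether, where the ring forces a cis fusion and the bulky samarium‑bound oxygen turns away from the acceptor, so the hydroxyl ends on the convex face syn to both ring‑fusion hydrogens; the samarium dienolate is protonated on work‑up and leaves the α‑methyl enone intact.

Step 8
Reactants: 16 hydroxy enone
Product: 17 (3S,3aS,8aS)‑3,6,8,8‑tetramethyl‑3‑(triethylsilyloxy)‑2,3,3a,4,8,8a‑hexahydroazulen‑5(1H)‑one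
Conditions: Et3SiOTf (1.2 equiv), 2,6‑lutidine, CH2Cl2, −78 °C
Reagents that add atoms: triethylsilyl trifluoromethanesulfonate, CC[Si](CC)(CC)OS(=O)(=O)C(F)(F)F
Why: Silyl triflate protection of the exposed tertiary alcohol keeps it inert toward the borane, base and copper used later.

Step 9
Reactants: 17 silyloxy enone
Product: 18 (3S,3aS,5R,8aS)‑3,6,8,8‑tetramethyl‑3‑(triethylsilyloxy)‑1,2,3,3a,4,5,8,8a‑octahydroazulen‑5‑ol
Conditions: (S)‑1‑methyl‑3,3‑diphenyl‑tetrahydro‑1H,3H‑pyrrolo[1,2‑c][1,3,2]oxazaborole (20 mol%), BH3·SMe2 (0.7 equiv), THF, −30 °C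
Reagents that add atoms: none
Why: Corey–Bakshi–Shibata reduction in which the α‑methyl alkenyl arm acts as the large group, so the S catalyst gives the 5R allylic alcohol (hydroxyl trans to the ring‑fusion hydrogens) under reagent control.

Step 10
Reactants: 18 allylic alcohol
Product: 19 (3S,3aS,5R,8aS)‑3,6,8,8‑tetramethyl‑3‑(triethylsilyloxy)‑1,2,3,3a,4,5,8,8a‑octahydroazulen‑5‑yl 2‑(diphenylphosphanyl)benzoate
Conditions: 2‑(diphenylphosphanyl)benzoic acid, DCC, 4‑(dimethylamino)pyridine (cat.), CH2Cl2, 25 °C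
Reagents that add atoms: 2‑(diphenylphosphanyl)benzoic acid, OC(=O)c1ccccc1P(c1ccccc1)c1ccccc1
Why: Steglich esterification of the secondary allylic alcohol with retention installs a leaving group that carries a copper‑binding phosphine.

**Right fragment**

Step 11
Reactants: 20 5‑bromo‑2‑methylpent‑2‑ene
Product: 21 6‑methylhept‑5‑en‑1‑yne
Conditions: NaC≡CH (18% in xylene), DMSO/THF, 10 → 25 °C
Reagents that add atoms: sodium acetylide, [Na+].[C-]#C
Why: SN2 alkylation of acetylide by a primary homoallylic bromide.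

Step 12
Reactants: 21 6‑methylhept‑5‑en‑1‑yne
Product: 23 (1E)‑1‑iodo‑2,6‑dimethylhepta‑1,5‑diene, via alkenylalane 22 (not isolated)
Conditions: AlMe3 (2 equiv), Cp2ZrCl2 (20 mol%), CH2Cl2, 0 → 25 °C; then I2, THF, −30 °C
Reagents that add atoms: trimethylaluminium, C[Al](C)C; iodine, II
Why: Negishi zirconium‑catalysed carboalumination adds methyl and aluminium syn across the terminal alkyne, and iodinolysis with retention fixes the E trisubstituted alkene.

Step 13
Reactants: 23 (1E)‑1‑iodo‑2,6‑dimethylhepta‑1,5‑diene; 24 ethyl 3‑iodopropanoate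
Product: 26 ethyl (4E)‑5,9‑dimethyldeca‑4,8‑dienoate, via zinc homoenolate 25 (not isolated)
Conditions: 24, Zn dust (BrCH2CH2Br, Me3SiCl), THF/DMA, 40 °C; then 23, Pd(PPh3)4 (3 mol%), 50 °C
Reagents that add atoms: none
Why: Negishi sp2–sp3 cross‑coupling of the zinc homoenolate with the alkenyl iodide proceeds with retention of the E geometry.

Step 14
Reactants: 26 ethyl (4E)‑5,9‑dimethyldeca‑4,8‑dienoate
Product: 27 (4E)‑N‑methoxy‑N,5,9‑trimethyldeca‑4,8‑dienamide
Conditions: MeNH(OMe)·HCl (1.5 equiv), i‑PrMgCl (3 equiv), THF, −20 °C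
Reagents that add atoms: N,O‑dimethylhydroxylamine hydrochloride, CNOC.Cl
Why: Direct aminolysis of the ester by the magnesium amide gives the Weinreb amide.

Step 15
Reactants: 27 Weinreb amide
Product: 28 3‑[(2S,3S)‑3‑{2‑[(2S)‑3,3‑dimethyloxiran‑2‑yl]ethyl}‑3‑methyloxiran‑2‑yl]‑N‑methoxy‑N‑methylpropanamide
Conditions: 1,2:4,5‑di‑O‑isopropylidene‑β‑L‑erythro‑2,3‑hexodiulo‑2,6‑pyranose (L‑fructose‑derived Shi ketone, 0.6 equiv), KHSO5 (as Oxone), K2CO3, Bu4NHSO4, MeCN/CH2(OMe)2/aq. Na2B4O7 buffer (pH 10.5), 0 °C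
Reagents that add atoms: potassium peroxymonosulfate, [K+].[O-]OS(=O)(=O)O
Why: Shi dioxirane epoxidation of both trisubstituted alkenes through the spiro transition state, in which the L‑series ketone gives the (S,S) and (S) epoxides that fix the later ring‑fusion centres.

Step 16
Reactants: 28 bis‑epoxy Weinreb amide
Product: 29 1‑[(2S,3S)‑3‑{2‑[(2S)‑3,3‑dimethyloxiran‑2‑yl]ethyl}‑3‑methyloxiran‑2‑yl]hex‑5‑en‑3‑one
Conditions: CH2=CHCH2MgBr (1.3 equiv), THF, −78 °C; cold aq. NH4Cl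
Reagents that add atoms: allylmagnesium bromide, C=CC[Mg]Br
Why: Weinreb ketone synthesis, where the chelated tetrahedral adduct prevents over‑addition and the trisubstituted epoxides are inert at −78 °C.

Step 17
Reactants: 29 bis‑epoxy allyl ketone
Product: 30 (3Z)‑tert‑butyldimethylsilyl dienol ether of 29
Conditions: t‑BuMe2SiCl (in situ), KN(SiMe3)2, THF, −78 °C
Reagents that add atoms: tert‑butylchlorodimethylsilane, CC(C)(C)[Si](C)(C)Cl
Why: Deprotonation occurs only at the doubly activated (α‑keto, allylic) CH2 and O‑silylation gives the Z 2‑silyloxy diene before the enolate can open an epoxide.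

Step 18
Reactants: 30 bis‑epoxy silyl dienol ether
Product: 32 (3S,5aS,6S,9aS)‑6‑ethenyl‑3‑hydroxy‑2,2,5a‑trimethyloctahydro‑1‑benzoxepin‑7(2H)‑one, via silyl ether 31 (not isolated)
Conditions: Me3SiOTf (1.1 equiv), 2,6‑di‑tert‑butyl‑4‑methylpyridine, CH2Cl2, −78 °C; aq. NaHCO3; then 1 M HCl, THF, 0 °C
Reagents that add atoms: none
Why: Epoxonium tandem oxa/carbacyclisation, in which the silyl‑activated terminal epoxide is opened at its tertiary carbon by the internal epoxide oxygen (oxepane, retention at both secondary C–O carbons) and the resulting epoxonium is opened anti at its tertiary carbon by the α‑carbon of the Z dienol ether through a chair (cyclohexanone, inversion at C5a, equatorial vinyl), giving the trans‑fused 5aS,6S,9aS bicycle.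

Step 19
Reactants: 32 hydroxy ketone
Product: 33 (3S,5aS,6S,7R,9aS)‑6‑ethenyl‑2,2,5a,7‑tetramethyldecahydro‑1‑benzoxepine‑3,7‑diol
Conditions: CeCl3 (3 equiv), MeMgBr (3 equiv), THF, −78 → 0 °C
Reagents that add atoms: methylmagnesium bromide, C[Mg]Br
Why: Organocerium 1,2‑addition in which the axial C5a methyl blocks axial attack, so methyl enters equatorially and gives the axial 7R tertiary alcohol, while CeCl3 suppresses enolisation of the α‑vinyl ketone.

Step 20
Reactants: 33 diol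
Product: 34 bis(triethylsilyl) ether of 33
Conditions: Et3SiOTf (2.5 equiv), 2,6‑lutidine, CH2Cl2, −78 → 25 °C
Reagents that add atoms: triethylsilyl trifluoromethanesulfonate, CC[Si](CC)(CC)OS(=O)(=O)C(F)(F)F
Why: Silyl triflate silylates both the secondary and the hindered tertiary alcohol, leaving the vinyl group as the only reactive site.

**Fragment union and endgame**

Step 21
Reactants: 34 vinyl bis‑silyl ether; 19 allylic phosphinobenzoate
Product: 37 tris(triethylsilyl) ether of triol 38, via alkylborane 35 (not isolated), via methoxyborate 36 (not isolated)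
Conditions: 34, 9‑BBN dimer (0.55 equiv), THF, 60 °C; KOMe (1.1 equiv), 25 °C; then 19 (0.9 equiv), CuCl (10 mol%), THF/1,4‑dioxane, 40 °C
Reagents that add atoms: none
Why: Proposed new method: a phosphine‑directed, copper‑catalysed syn‑SN2′ allyl–alkyl coupling of a B‑alkyl‑9‑BBN methoxyborate with an allylic 2‑(diphenylphosphanyl)benzoate, in which the ester phosphine binds monovalent copper, the borate transfers its primary alkyl group to that copper, the tethered alkylcopper adds to the γ‑carbon (C7 of 19) on the face of the leaving group, and trivalent copper reductively eliminates as the carboxylate leaves, so the 5R carbinol centre sets the new C–C bond and its stereocentre by 1,3‑syn transfer while the alkene moves to the position it has in the target; the closest known reaction types are the phosphine‑directed copper‑mediated allylic substitution of such benzoates with Grignard reagents and the undirected copper‑catalysed γ‑selective coupling of alkyl‑9‑BBN borates with allylic phosphates, neither of which has been shown for a borate delivered to a ring‑embedded neopentyl γ‑carbon.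

Step 22
Reactants: 37 tris‑silyl ether
Product: 38 triol
Conditions: HF·pyridine, pyridine, THF, 0 → 25 °C
Reagents that add atoms: none
Why: Buffered fluoride desilylation cleaves all three triethylsilyl ethers without ionising the tertiary alcohols or isomerising the trisubstituted alkene.

Step 23
Reactants: 38 triol
Product: 39 target
Conditions: Dess–Martin periodinane (1.3 equiv), NaHCO3, CH2Cl2, 25 °C
Reagents that add atoms: none
Why: Dess–Martin oxidation converts the only secondary alcohol to the oxepanone (erasing the temporary 3S centre) and cannot oxidise the two tertiary alcohols.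

**Compound list**

1 | isobutyraldehyde (2‑methylpropanal) | CC(C)C=O | starting material
2 | pent‑1‑en‑3‑one | CCC(=O)C=C | starting material
3 | 2,2‑dimethyl‑5‑oxoheptanal (in situ) | CCC(=O)CCC(C)(C)C=O | intermediate
4 | 2,4,4‑trimethylcyclohex‑2‑en‑1‑one | CC1=CC(C)(C)CCC1=O | intermediate
5 | 2,4,4‑trimethylcyclohexa‑2,5‑dien‑1‑one | CC1=CC(C)(C)C=CC1=O | intermediate
6 | but‑3‑en‑2‑one | CC(=O)C=C | starting material
7 | 4‑bromobutan‑2‑one (in situ) | CC(=O)CCBr | intermediate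
8 | 2‑(2‑bromoethyl)‑2‑methyl‑1,3‑dioxolane | CC1(CCBr)OCCO1 | intermediate
9 | [2‑(2‑methyl‑1,3‑dioxolan‑2‑yl)ethyl]magnesium bromide (in situ) | CC1(CC[Mg]Br)OCCO1 | intermediate
10 | bromomagnesium (3S)‑4,4,6‑trimethyl‑3‑[2‑(2‑methyl‑1,3‑dioxolan‑2‑yl)ethyl]cyclohexa‑1,5‑dien‑1‑olate (in situ) | CC1=CC(C)(C)[C@@H](CCC2(C)OCCO2)C=C1O[Mg]Br | intermediate
11 | trimethyl({(3S)‑4,4,6‑trimethyl‑3‑[2‑(2‑methyl‑1,3‑dioxolan‑2‑yl)ethyl]cyclohexa‑1,5‑dien‑1‑yl}oxy)silane | CC1=CC(C)(C)[C@@H](CCC2(C)OCCO2)C=C1O[Si](C)(C)C | intermediate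
12 | trimethyl({(1R,5S,6S)‑2,4,4‑trimethyl‑5‑[2‑(2‑methyl‑1,3‑dioxolan‑2‑yl)ethyl]bicyclo[4.1.0]hept‑2‑en‑1‑yl}oxy)silane (cyclopropane anti to the side chain) | CC1=CC(C)(C)[C@@H](CCC2(C)OCCO2)[C@@H]2C[C@]12O[Si](C)(C)C | intermediate
13 | 6‑chloro‑2,4,4‑trimethyl‑5‑[2‑(2‑methyl‑1,3‑dioxolan‑2‑yl)ethyl]cyclohept‑2‑en‑1‑one, side‑chain carbon as in 11, both epimers at C–Cl (in situ) | CC1=CC(C)(C)[C@@H](CCC2(C)OCCO2)C(Cl)CC1=O | intermediate
14 | (5S)‑2,4,4‑trimethyl‑5‑[2‑(2‑methyl‑1,3‑dioxolan‑2‑yl)ethyl]cyclohepta‑2,6‑dien‑1‑one (in situ) | CC1=CC(C)(C)[C@@H](CCC2(C)OCCO2)C=CC1=O | intermediate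
15 | (5S)‑2,4,4‑trimethyl‑5‑(3‑oxobutyl)cyclohepta‑2,6‑dien‑1‑one | CC1=CC(C)(C)[C@@H](CCC(C)=O)C=CC1=O | intermediate
16 | (3S,3aS,8aS)‑3‑hydroxy‑3,6,8,8‑tetramethyl‑2,3,3a,4,8,8a‑hexahydroazulen‑5(1H)‑one (cis‑fused, OH syn to both ring‑fusion H) | CC1=CC(C)(C)[C@H]2CC[C@](C)(O)[C@H]2CC1=O | intermediate
17 | (3S,3aS,8aS)‑3,6,8,8‑tetramethyl‑3‑(triethylsilyloxy)‑2,3,3a,4,8,8a‑hexahydroazulen‑5(1H)‑one | CC1=CC(C)(C)[C@H]2CC[C@](C)(O[Si](CC)(CC)CC)[C@H]2CC1=O | intermediate
18 | (3S,3aS,5R,8aS)‑3,6,8,8‑tetramethyl‑3‑(triethylsilyloxy)‑1,2,3,3a,4,5,8,8a‑octahydroazulen‑5‑ol | CC1=CC(C)(C)[C@H]2CC[C@](C)(O[Si](CC)(CC)CC)[C@H]2C[C@H]1O | intermediate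
19 | (3S,3aS,5R,8aS)‑3,6,8,8‑tetramethyl‑3‑(triethylsilyloxy)‑1,2,3,3a,4,5,8,8a‑octahydroazulen‑5‑yl 2‑(diphenylphosphanyl)benzoate | CC1=CC(C)(C)[C@H]2CC[C@](C)(O[Si](CC)(CC)CC)[C@H]2C[C@H]1OC(=O)c1ccccc1P(c1ccccc1)c1ccccc1 | intermediate
20 | 5‑bromo‑2‑methylpent‑2‑ene | CC(C)=CCCBr | starting material
21 | 6‑methylhept‑5‑en‑1‑yne | CC(C)=CCCC#C | intermediate
22 | [(1E)‑2,6‑dimethylhepta‑1,5‑dien‑1‑yl]dimethylalane (in situ) | CC(C)=CCC/C(C)=C/[Al](C)C | intermediate
23 | (1E)‑1‑iodo‑2,6‑dimethylhepta‑1,5‑diene | CC(C)=CCC/C(C)=C/I | intermediate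
24 | ethyl 3‑iodopropanoate | CCOC(=O)CCI | starting material
25 | (3‑ethoxy‑3‑oxopropyl)zinc iodide (in situ) | CCOC(=O)CC[Zn]I | intermediate
26 | ethyl (4E)‑5,9‑dimethyldeca‑4,8‑dienoate | CCOC(=O)CC/C=C(\C)CCC=C(C)C | intermediate
27 | (4E)‑N‑methoxy‑N,5,9‑trimethyldeca‑4,8‑dienamide | CON(C)C(=O)CC/C=C(\C)CCC=C(C)C | intermediate
28 | 3‑[(2S,3S)‑3‑{2‑[(2S)‑3,3‑dimethyloxiran‑2‑yl]ethyl}‑3‑methyloxiran‑2‑yl]‑N‑methoxy‑N‑methylpropanamide | CON(C)C(=O)CC[C@@H]1O[C@@]1(C)CC[C@@H]1OC1(C)C | intermediate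
29 | 1‑[(2S,3S)‑3‑{2‑[(2S)‑3,3‑dimethyloxiran‑2‑yl]ethyl}‑3‑methyloxiran‑2‑yl]hex‑5‑en‑3‑one | C=CCC(=O)CC[C@@H]1O[C@@]1(C)CC[C@@H]1OC1(C)C | intermediate
30 | tert‑butyl({(3Z)‑1‑[(2S,3S)‑3‑{2‑[(2S)‑3,3‑dimethyloxiran‑2‑yl]ethyl}‑3‑methyloxiran‑2‑yl]hexa‑3,5‑dien‑3‑yl}oxy)dimethylsilane | C=C/C=C(\O[Si](C)(C)C(C)(C)C)CC[C@@H]1O[C@@]1(C)CC[C@@H]1OC1(C)C | intermediate
31 | (3S,5aS,6S,9aS)‑6‑ethenyl‑2,2,5a‑trimethyl‑3‑(trimethylsilyloxy)octahydro‑1‑benzoxepin‑7(2H)‑one (in situ) | C=C[C@H]1[C@]2(C)CC[C@H](O[Si](C)(C)C)C(C)(C)O[C@H]2CCC1=O | intermediate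
32 | (3S,5aS,6S,9aS)‑6‑ethenyl‑3‑hydroxy‑2,2,5a‑trimethyloctahydro‑1‑benzoxepin‑7(2H)‑one (trans‑fused, equatorial vinyl) | C=C[C@H]1[C@]2(C)CC[C@H](O)C(C)(C)O[C@H]2CCC1=O | intermediate
33 | (3S,5aS,6S,7R,9aS)‑6‑ethenyl‑2,2,5a,7‑tetramethyldecahydro‑1‑benzoxepine‑3,7‑diol (axial 7‑OH) | C=C[C@H]1[C@]2(C)CC[C@H](O)C(C)(C)O[C@H]2CC[C@@]1(C)O | intermediate
34 | (3S,5aS,6S,7R,9aS)‑6‑ethenyl‑2,2,5a,7‑tetramethyl‑3,7‑bis(triethylsilyloxy)decahydro‑1‑benzoxepine | C=C[C@H]1[C@]2(C)CC[C@H](O[Si](CC)(CC)CC)C(C)(C)O[C@H]2CC[C@@]1(C)O[Si](CC)(CC)CC | intermediate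
35 | 9‑{2‑[(3S,5aS,6S,7R,9aS)‑2,2,5a,7‑tetramethyl‑3,7‑bis(triethylsilyloxy)decahydro‑1‑benzoxepin‑6‑yl]ethyl}‑9‑borabicyclo[3.3.1]nonane (in situ) | C1CCC2CCCC1B2CC[C@H]1[C@]2(C)CC[C@H](O[Si](CC)(CC)CC)C(C)(C)O[C@H]2CC[C@@]1(C)O[Si](CC)(CC)CC | intermediate
36 | potassium B‑methoxy borate of 35 (in situ) | [K+].CO[B-]1(CC[C@H]2[C@]3(C)CC[C@H](O[Si](CC)(CC)CC)C(C)(C)O[C@H]3CC[C@@]2(C)O[Si](CC)(CC)CC)C2CCCC1CCC2 | intermediate
37 | tris(triethylsilyl) ether of 38 | CC1=CC[C@H]2[C@H](CC[C@]2(C)O[Si](CC)(CC)CC)C(C)(C)[C@@H]1CC[C@H]1[C@]2(C)CC[C@H](O[Si](CC)(CC)CC)C(C)(C)O[C@H]2CC[C@@]1(C)O[Si](CC)(CC)CC | intermediate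
38 | (3S,5aS,6S,7R,9aS)‑6‑{2‑[(1S,3aS,5R,8aS)‑1‑hydroxy‑1,4,4,6‑tetramethyl‑1,2,3,3a,4,5,8,8a‑octahydroazulen‑5‑yl]ethyl}‑2,2,5a,7‑tetramethyldecahydro‑1‑benzoxepine‑3,7‑diol | CC1=CC[C@H]2[C@H](CC[C@]2(C)O)C(C)(C)[C@@H]1CC[C@H]1[C@]2(C)CC[C@H](O)C(C)(C)O[C@H]2CC[C@@]1(C)O | intermediate
39 | (5aS,6S,7R,9aS)‑7‑hydroxy‑6‑{2‑[(1S,3aS,5R,8aS)‑1‑hydroxy‑1,4,4,6‑tetramethyl‑1,2,3,3a,4,5,8,8a‑octahydroazulen‑5‑yl]ethyl}‑2,2,5a,7‑tetramethyloctahydro‑1‑benzoxepin‑3(2H)‑one | CC1=CC[C@H]2[C@H](CC[C@]2(C)O)C(C)(C)[C@@H]1CC[C@H]1[C@]2(C)CCC(=O)C(C)(C)O[C@H]2CC[C@@]1(C)O | target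

**Totals and risks**

Total step count: 23. Longest linear sequence: 13 steps (steps 11–20, then 21–23); the left branch contributes 9 linear steps plus the one‑step side branch (step 3).

Most likely to fail:

1. Step 21 (the proposed directed coupling). Transmetalation from the borate to phosphine‑bound copper may be slow, and direct substitution at the carbinol carbon or an undirected anti pathway could erode regio‑ and stereocontrol at the hindered carbon. The fallback uses known chemistry, sets out from 34 and 18, and returns at 37. Cross‑metathesis of 34 with methyl acrylate (second‑generation Hoveyda–Grubbs catalyst) gives methyl enoate F1. Hydrogenation (H2, Pd/C) gives saturated ester F2, and LiOH gives propanoic acid F3. Steglich esterification of F3 with alcohol 18 (DCC, 4‑(dimethylamino)pyridine, retention) gives allylic ester F4. Ireland–Claisen rearrangement (KN(SiMe3)2, Me3SiCl, −78 °C, then 80 °C) transfers the ester α‑carbon suprafacially to C7 on the face of the C5–O bond and gives Claisen acid F5 as a mixture at the new α‑carbon. Barton decarboxylation through thiohydroxamate ester F6 (N‑hydroxypyridine‑2‑thione, DCC; then hν, t‑BuSH) removes the carboxyl group and gives 37 with the same stereocentre as the main route.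

2. Step 18 (epoxonium cascade). The silyl triflate may activate the internal epoxide first (carbocycle without oxepane), an epoxide may undergo a hydride shift, or the dienol ether may be lost by protodesilylation. The fallback replaces the Mukaiyama‑type donor by a chromatography‑stable Sakurai‑type donor, sets out from 28, and returns at 32. Addition of CH2=CHMgBr to 28 gives vinyl ketone F7. Cross‑metathesis with allyltrimethylsilane (second‑generation Grubbs catalyst) gives γ‑silyl enone F8. With Me3SiOTf (20 mol%) and 2,6‑di‑tert‑butyl‑4‑methylpyridine at −78 °C the same epoxonium is trapped by the α‑carbon of the vinylogous allylsilane (SE2′, the alkene moving out to the vinyl group). The released silyl group caps the oxepane alkoxide to give 31, and the acidic work‑up of step 18 gives 32.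

3. Step 7 (SmI2 cyclisation). The dienone radical anion may dimerise at its β‑carbons, the product enone may be over‑reduced, or the carbinol epimer may form. The fallback switches from ketyl chemistry to a metal‑hydride hydrogen‑atom‑transfer radical cyclisation, sets out from 15, and returns at 17. Kinetic enolisation of the methyl ketone (LiN(i‑Pr)2, Et3SiCl, THF, −78 °C) gives silyl enol ether F9. With Fe(acac)3 and PhSiH3 in EtOH at 60 °C, hydrogen‑atom transfer gives the tertiary α‑silyloxy radical, which closes 5‑exo onto the adjacent β‑carbon of the dienone (Giese cyclisation, cis fusion, silyloxy group on the convex face) and gives 17 directly, so step 8 is skipped.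

Further compounds
F1 | step 21 | methyl (2E)‑3‑[(3S,5aS,6S,7R,9aS)‑2,2,5a,7‑tetramethyl‑3,7‑bis(triethylsilyloxy)decahydro‑1‑benzoxepin‑6‑yl]prop‑2‑enoate | COC(=O)/C=C/[C@H]1[C@]2(C)CC[C@H](O[Si](CC)(CC)CC)C(C)(C)O[C@H]2CC[C@@]1(C)O[Si](CC)(CC)CC
F2 | step 21 | methyl 3‑[(3S,5aS,6S,7R,9aS)‑2,2,5a,7‑tetramethyl‑3,7‑bis(triethylsilyloxy)decahydro‑1‑benzoxepin‑6‑yl]propanoate | COC(=O)CC[C@H]1[C@]2(C)CC[C@H](O[Si](CC)(CC)CC)C(C)(C)O[C@H]2CC[C@@]1(C)O[Si](CC)(CC)CC
F3 | step 21 | 3‑[(3S,5aS,6S,7R,9aS)‑2,2,5a,7‑tetramethyl‑3,7‑bis(triethylsilyloxy)decahydro‑1‑benzoxepin‑6‑yl]propanoic acid | OC(=O)CC[C@H]1[C@]2(C)CC[C@H](O[Si](CC)(CC)CC)C(C)(C)O[C@H]2CC[C@@]1(C)O[Si](CC)(CC)CC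
F4 | step 21 | ester of acid F3 with alcohol 18 | CC1=CC(C)(C)[C@H]2CC[C@](C)(O[Si](CC)(CC)CC)[C@H]2C[C@H]1OC(=O)CC[C@H]1[C@]2(C)CC[C@H](O[Si](CC)(CC)CC)C(C)(C)O[C@H]2CC[C@@]1(C)O[Si](CC)(CC)CC
F5 | step 21 | 37 bearing a carboxyl group on the bridge carbon next to the hydroazulene (both epimers at that carbon) | CC1=CC[C@H]2[C@H](CC[C@]2(C)O[Si](CC)(CC)CC)C(C)(C)[C@@H]1C(C(O)=O)C[C@H]1[C@]2(C)CC[C@H](O[Si](CC)(CC)CC)C(C)(C)O[C@H]2CC[C@@]1(C)O[Si](CC)(CC)CC
F6 | step 21 | 2‑thioxopyridin‑1(2H)‑yl ester of F5 | CC1=CC[C@H]2[C@H](CC[C@]2(C)O[Si](CC)(CC)CC)C(C)(C)[C@@H]1C(C(=O)ON3C=CC=CC3=S)C[C@H]1[C@]2(C)CC[C@H](O[Si](CC)(CC)CC)C(C)(C)O[C@H]2CC[C@@]1(C)O[Si](CC)(CC)CC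
F7 | step 18 | 5‑[(2S,3S)‑3‑{2‑[(2S)‑3,3‑dimethyloxiran‑2‑yl]ethyl}‑3‑methyloxiran‑2‑yl]pent‑1‑en‑3‑one | C=CC(=O)CC[C@@H]1O[C@@]1(C)CC[C@@H]1OC1(C)C
F8 | step 18 | (4E)‑1‑[(2S,3S)‑3‑{2‑[(2S)‑3,3‑dimethyloxiran‑2‑yl]ethyl}‑3‑methyloxiran‑2‑yl]‑6‑(trimethylsilyl)hex‑4‑en‑3‑one | C[Si](C)(C)C/C=C/C(=O)CC[C@@H]1O[C@@]1(C)CC[C@@H]1OC1(C)C
F9 | step 7 | (5S)‑2,4,4‑trimethyl‑5‑[3‑(triethylsilyloxy)but‑3‑en‑1‑yl]cyclohepta‑2,6‑dien‑1‑one | CC1=CC(C)(C)[C@@H](CCC(=C)O[Si](CC)(CC)CC)C=CC1=O
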